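The runs come from a simulation for substances that don't exist, noise included.

Amounts of starting material from 0.10 M to 0.22 M, at 7.1 mM of catalyst, end on nearly the same reading of target, with a mean of 57.8% over the last readings. So c(starting material) does not show in these plateaus, but c(catalyst) does: Wednesday's run, with 11 mM, ends at 63.2%.

| flask | starting material | catalyst | remark | time |
|---|---|---|---|---|
| Tuesday's | 0.10 M | 7.1 mM | run made earlier |  |
| Thursday's | 0.14 M | 7.1 mM | run made earlier |  |
| Sunday's | 0.22 M | 7.1 mM | run made earlier |  |
| Wednesday's | 0.10 M | 11 mM | run made earlier |  |
| ash | 0.10 M | 7.1 mM | a single well-mixed tank run continuously and read at steady state, 10 min in it on average |  |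
| cedar | 0.10 M (fed, over 8.00 min) | 7.1 mM | a stirred flask in which starting material is dosed at a steady rate over 8.00 min without added volume, worked up at 10 min | 10 min |
| alder | 0.10 M | 7.1 mM | a closed flask charged with all of it at once and left for 10 min | 10 min |

| run | time / min | target / % |
|---|---|---|
| Tuesday's | 1.00 | 65.1 |
| Tuesday's | 2.00 | 60.6 |
| Tuesday's | 3.00 | 58.7 |
| Tuesday's | 4.00 | 58.5 |
| Tuesday's | 5.00 | 58.1 |
| Tuesday's | 6.00 | 58.2 |
| Thursday's | 1.33 | 64.2 |
| Thursday's | 2.50 | 60.0 |
| Thursday's | 4.00 | 58.8 |
| Thursday's | 5.00 | 57.8 |
| Thursday's | 6.00 | 58.2 |
| Thursday's | 8.00 | 57.5 |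
| Sunday's | 0.500 | 61.7 |
| Sunday's | 1.50 | 62.9 |
| Sunday's | 3.00 | 59.6 |
| Sunday's | 4.00 | 58.7 |
| Sunday's | 6.00 | 58.0 |
| Sunday's | 8.00 | 57.8 |
| Wednesday's | 0.667 | 74.2 |
| Wednesday's | 1.33 | 69.3 |
| Wednesday's | 2.50 | 65.4 |
| Wednesday's | 4.00 | 64.0 |
| Wednesday's | 8.00 | 63.2 |

(standard deviation of a reading: 0.3 percentage points)

- the stated concentrations are those of everything mixed, before any reaction; amounts are the same in each set-up
- steps that have been proposed: starting material + catalyst -> catalyst + target; target <-> isomer of the product; starting material -> side product
- the feed brings no volume worth counting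
- the earlier runs were made in a closed, stirred flask

* the set-up with the highest amount of target at the outlet or at the end, in percent of the starting material put in ("none" if the first two lie within 2 percentage points) (ash / cedar / alder / none)
* amount of target at the outlet or at the end, in percent of the starting material put in, ash
* amount of target at the outlet or at the end, in percent of the starting material put in, cedar
* amount of target at the outlet or at the end, in percent of the starting material put in, alder

I read this as two losses of starting material, each first order in it, one through the catalyst and one to side product, after which target shares with its isomer in a constant ratio. The two plateaus, readings with their scatter, then give 2.24 mM, the crossing concentration c×, the c(catalyst) at which on this reading both routes run equally fast. The ratio c(catalyst)/c× is the selectivity factor, and c(catalyst)/(c(catalyst)+c×) of what reacts goes towards target. The same readings put target at 76.0% of target plus isomer at rest. Ash, cedar and alder each hold 7.1 mM of catalyst, so I reckon that each sends 76.0% that way. I expect alder at 57.8% and the other two within 2 percentage points of it, hence no winner.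

The forecast says 58.6% for ash, 58.5% for cedar and 58% for alder: “All lie within 2 points, so none.”

Ash gives 58.2%, cedar 58.4% and alder 58.0%, so the answer is none. In cedar c(starting material) peaks at 0.00298 M, far below the 0.10 M charged at once in alder, yet target barely moves. The crossing puts cedar's side product, a species outside the readings so far, at 24.0%, and cedar holds 24.6%.

    starting material + catalyst → catalyst + target (k = 7.43 M⁻¹ s⁻¹)
    target ⇌ isomer of the product (K = 0.300, k = 0.00381 s⁻¹)
    starting material → side product (k = 0.0172 s⁻¹)

The neighbour of cedar with 0.0018 M of catalyst lies below the crossing, and I reckon target there at 33.9% and side product at 55.4%. That flask gives 33.9% and 56.2%.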